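## Structural features

The target is a 6,7-seco-ent-kaurane spirolactone (locants C1–C20 are the diterpenoid ones, C17 being the methyl group on C16). Ring A (C1–C5, C10) is a 4,4-dimethylcyclohex-2-en-1-one whose C10 is the spiro atom of a δ-lactone (C10–C20H2–O–C7(=O)–C8–C9); the lactone is cis-fused through C8–C9 to cyclohexane ring C (C8, C9, C11–C14), and C8 and C13 are bridged by C15(=O)–C16(OH)(C17H3), which closes ring D and gives a bicyclo[3.2.1]octane. There are six stereocentres, four of them contiguous (C5, C10, C9, C8) and two of these quaternary (spiro C10, bridgehead C8 carrying both C7 and C15); C20 is cis to the C6 hydroxymethyl group on ring A, H9 is cis to C15 on the lactone, and the C16 hydroxyl is exo (anti to the C9–C11–C12 bridge). The fragile groups are the non-enolisable β-keto lactone at C8 (open to retro-Claisen cleavage by nucleophilic base), the tertiary α-ketol at C15/C16 (acyloin shift), the enone and the free primary C6 carbinol. The real difficulty is the congested C5–C10–C9–C8 array together with the need to hold four oxygenated carbons (C6, C20, C7, C15) at different oxidation levels. A helpful feature is that neither C1 (C10 and C4 quaternary, C2 vinylic) nor C7 can be enolised once the skeleton stands, so C16–H is then the only acidic C–H. The key step exploits the make-up of ring A: C3, C4 and the two methyl groups are 2-methylpropanal, C2–C1–C10 with C20 is an acetoacetate, and C5–C6 is a two-carbon oxygenated aldehyde, so C4–C5 is a Michael bond and C2=C3 an aldol-condensation bond, and the quaternary C4 leaves the aldehyde without α-hydrogen and thus with a single condensation mode.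

## Logic of the disconnections

25 to 23 (through 24): the C16–O bond and the O6–Si bond are cut. In 23 the C16–H is the only enolisable position and the exo face of ring D is open, so the tertiary carbinol can be written last. This removes the α-ketol and one stereocentre from every earlier step. The forward step must deliver oxygen to the exo face with a non-nucleophilic base.

23 to 21 (through 22): the C13–C16 bond of ring D is cut. A C16 radical tethered through an sp3 C15 to C8 sits in a hex-5-enyl relation to the C12=C13 bond, so 5-exo closure gives the bicyclo[3.2.1]octane and C13 follows from the bridging. The tetracycle is reduced to a cis-fused bicyclic lactone with a side chain. The demand is that C15 is a carbinol during the closure (re-oxidised in 23) and that ring closure outruns hydrogen transfer.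

21 to 16 and 19: the C15–C16 bond is cut. C15 of 16 is the only strongly electrophilic carbonyl carbon and 16 has no acidic C–H, so a two-carbon carbanion that already carries the radical leaving group can be added; 19 comes from 17 and 18 in one step. The forward addition must be run cold to avoid retro-aldol loss of C15.

16 to 14 and 15, and 15 back to 11 (through 13 and 12): the C9–C11 and C8–C14 bonds of ring C are cut. A suprafacial [4+2] addition sets the cis ring fusion and the quaternary C8 at once, and the C15 formyl group that activates the dienophile is the carbon needed for ring D. The dienophile is traced to 11 by cutting C8–C15 (formylation) and by restoring C8–C9 as a single bond (selenoxide route). The demand is attack of 14 on the face of C8=C9 next to the flat C1 carbonyl and away from the C5/C4 flank.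

11 to 8 (through 10 and 9): the O20–C7 acyl bond is cut and the oxidation levels are levelled. All three carbonyl groups of 8 are reduced together and then C1 is re-oxidised as an allylic alcohol and C7 as the less hindered primary carbinol, so no protecting group is spent. The demand is two chemoselective oxidations. The C2=C3 bond made in 6 is kept all the way to 25 and is never hydrogenated, since it is the C2=C3 bond of 25 and since it keeps C1 non-enolisable in steps 7, 11 and 14.

8 to 6 and 7: the C9–C10 bond is cut. C10 of 6 is the α-carbon of a β-keto ester and a soft Michael donor; this creates the quaternary spiro carbon. The demand is attack anti to the C6 arm, which leaves C20 cis to C6.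

6 to 3 and 4 (through 5): the C4–C5 bond and the C2=C3 bond are cut, which opens ring A (key step). The silyl ether and the ethyl ester of 3 are retained: they keep O6 and O20 distinct to the end, and an ethyl β-keto ester does not decarboxylate under the acid used for ring closure. C5 of 6 has the spatial arrangement of C5 in 25; its descriptor changes from S to R in 8 only through the CIP priorities. The demand is face control at C5 and closure through the C2 enol.

3 to 1 and 2: the C5=C10 bond is cut (Knoevenagel), leaving three commercial materials.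

## Other disconnections considered

Alternative 1: The cut is C5–C10, made by a [3,3] shift that at the same time breaks a temporary O–C2 bond. The forward key step is an Ireland–Claisen rearrangement with ring contraction of a lactone enol silane, which gives the ring A cyclohexene acid A1.
- In its favour: C5 and C10 arise in one concerted step with chirality relayed from a single carbinol centre through a ring-constrained transition state. The two arms on C10 arrive already differentiated (C20 as a benzyl-type ether, C9–C8–C7 as a silylated propanol), so the quaternary centre does not depend on the facial selectivity of an alkylation. On this point it is better than the chosen plan, and on absolute control it is its equal.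
- Against it here: the substrate needs a stereodefined trisubstituted alkene and a lactone, which costs several steps. A1 carries the ring double bond at C1=C2 and no oxygen at C1, so the 1-oxo-2-ene has to be made by an oxidative allylic transposition. C6 is at the acid level and C7 at the alcohol level, the reverse of what the later steps need.
- Comparison: on step economy the chosen plan is clearly better, with ring A in two steps at the right oxidation pattern.

Alternative 2: The cut is C10–C20 and C5–C6 together. The forward key step is a [2+2] photocycloaddition of the ring A enone (C1 carbonyl, C10=C5) with acetylene A3, which gives the cis-fused cyclobutene A2; oxidative cleavage of its C20=C6 bond then gives the two one-carbon arms.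
- In its favour: the cis relation of C20 and C6 is guaranteed by the ring fusion, which is better than the chosen plan on relative configuration at C5/C10. A3 is symmetrical, so there is no regiochemical issue, and the C9–C8–C7 ester chain is in place before C10 becomes quaternary.
- Against it here: A2 would be racemic unless a chiral sensitiser or auxiliary is added, whereas the chosen plan sets C5 catalytically. Cleavage gives two aldehydes (C20 and C6) that must then be told apart. A2 is a β,γ-unsaturated ketone and can undergo secondary photoreactions. Ring A is saturated, so C2=C3 must be introduced late, at a stage where a second enolisable ketone may be present.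
- Comparison: the step count to the spirolactone is about equal for racemic material and longer for a single enantiomer.

Alternative 3: The cut is C15–C16 in ring D. The forward key step is an SmI2 pinacol coupling of a C15 aldehyde on C8 with a C16 methyl ketone on C13, which gives the cis-15,16-diol A4; oxidation of the secondary C15 carbinol would follow.
- In its favour: ring D and the tertiary C16 carbinol are made in one step, without a separate enolate hydroxylation. For ring D alone it is shorter than the chosen sequence (steps 11–14) and is the better on that count.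
- Against it here: it needs an acetyl group on C13 cis to the C8 formyl group, a 1,3-pattern that a simple Diels–Alder reaction of 14 does not deliver, so ring C costs more steps. SmI2 would reduce the ring A enone, so ring A must be saturated as in A4; the C1 ketone then competes for ketyl formation and C2=C3 has to be reinstalled afterwards. The C16 configuration is fixed by the chelate geometry and cannot be tuned independently.
- Comparison: it is a ring D disconnection and does not compete with the ring A annulation; it could be combined with it. It is not adopted because it gives up the non-enolisable enone that protects C1 throughout the chosen route.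

Key step: step 2

Remark: 3 is used as the E/Z mixture on the assumption that the isomers equilibrate under the amine catalysis, and the (R,R) catalyst is written on the assumption that it shields the appropriate face; the (S,S) enantiomer, equally available, would be used if the sense of induction proved opposite.

## Route

Step 1
Reactants: 1 ethyl acetoacetate; 2 (tert-butyldimethylsilyloxy)acetaldehyde
Product: 3 ethyl (2E)-2-acetyl-4-[(tert-butyldimethylsilyl)oxy]but-2-enoate (formed together with the 2Z isomer and used as the mixture)
Conditions: piperidine (10 mol%), AcOH (10 mol%), 4 Å molecular sieves, CH2Cl2, 0 °C to rt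
Reagents that add atoms: none
Why: Knoevenagel condensation of an active methylene compound with an unhindered α-oxygenated aldehyde; low temperature and a slight excess of 2 should suppress the bis-adduct from a second Michael addition of 1.

Step 2
Reactants: 3 ethyl (2E/Z)-2-acetyl-4-[(tert-butyldimethylsilyl)oxy]but-2-enoate; 4 isobutyraldehyde
Product: 6 ethyl (1S,6S)-6-{[(tert-butyldimethylsilyl)oxy]methyl}-5,5-dimethyl-2-oxocyclohex-3-ene-1-carboxylate (ring A enone β-keto ester; trans isomer written, C10 epimerisable), via keto aldehyde 5 (not isolated)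
Conditions: 1-[(1R,2R)-2-aminocyclohexyl]-3-[3,5-bis(trifluoromethyl)phenyl]thiourea (20 mol%), PhCO2H (20 mol%), 4 (3 equiv), toluene, rt; then TsOH·H2O (30 mol%), 40 °C
Reagents that add atoms: none
Why: The primary amine condenses with 4 to an enamine whose C4 adds to C5 of 3 while the thiourea holds the 1,3-dicarbonyl unit, and hydrolysis of the iminium releases 5, which equilibrates with its cyclic hemiacetal. On acidification the C1 ketone enolises towards C2 and this enol attacks the aldehyde carbon C3 in a 6-(enolendo)-exo-trig aldol closure; loss of water gives the C2=C3 bond and ring A. The closest known reaction type is the amine-catalysed Michael addition of α,α-disubstituted aldehydes to doubly activated alkenes followed by a Robinson-type aldol condensation to a 4,4-disubstituted cyclohexenone. C5 is set by the catalyst, which should expose one face of the hydrogen-bonded acceptor, and both geometrical isomers of 3 are expected to funnel through the same bound form because they interconvert by reversible amine addition. C10 is not controlled here and need not be, since it remains epimerisable until step 3. The step needs closure through the C2 enol and not the more stable C10 enol; this is secured because attack from C10 would give a four-membered ring and because the quaternary C4 leaves the aldehyde unable to enolise or to dehydrate to a pyran. The mild acid and temperature are chosen so that the primary silyl ether and the ethyl ester should survive.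

Step 3
Reactants: 6 ethyl (1S,6S)-6-{[(tert-butyldimethylsilyl)oxy]methyl}-5,5-dimethyl-2-oxocyclohex-3-ene-1-carboxylate; 7 methyl acrylate
Product: 8 ethyl (1R,6R)-6-{[(tert-butyldimethylsilyl)oxy]methyl}-1-(3-methoxy-3-oxopropyl)-5,5-dimethyl-2-oxocyclohex-3-ene-1-carboxylate
Conditions: 7 (1.5 equiv), Cs2CO3 (20 mol%), MeCN, 0 °C to rt
Reagents that add atoms: none
Why: Michael addition of the β-keto ester enolate; C9 should enter anti to the neighbouring C5 silyloxymethyl arm, which makes C10 quaternary with C20 cis to C6. The transient ester enolate is protonated at once by unreacted 6, so a second Michael addition onto C3 is not expected.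

Step 4
Reactants: 8 ethyl (1R,6R)-6-{[(tert-butyldimethylsilyl)oxy]methyl}-1-(3-methoxy-3-oxopropyl)-5,5-dimethyl-2-oxocyclohex-3-ene-1-carboxylate
Product: 9 (5R,6S)-5-{[(tert-butyldimethylsilyl)oxy]methyl}-6-(hydroxymethyl)-6-(3-hydroxypropyl)-4,4-dimethylcyclohex-2-en-1-ol (C1 epimers)
Conditions: i-Bu2AlH (8 equiv), CH2Cl2, −78 to 0 °C; aq. potassium sodium tartrate
Reagents that add atoms: none
Why: Exhaustive hydride reduction: 1,2-reduction of the enone and reduction of both esters to primary carbinols; the C1 configuration is irrelevant because C1 is re-oxidised in step 5.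

Step 5
Reactants: 9 (5R,6S)-5-{[(tert-butyldimethylsilyl)oxy]methyl}-6-(hydroxymethyl)-6-(3-hydroxypropyl)-4,4-dimethylcyclohex-2-en-1-ol
Product: 10 (5R,6S)-5-{[(tert-butyldimethylsilyl)oxy]methyl}-6-(hydroxymethyl)-6-(3-hydroxypropyl)-4,4-dimethylcyclohex-2-en-1-one
Conditions: activated MnO2 (25 equiv), CH2Cl2, rt
Reagents that add atoms: none
Why: Allylic alcohol oxidation; MnO2 should leave the two saturated primary carbinols untouched and return the ring A enone without any protecting group.

Step 6
Reactants: 10 (5R,6S)-5-{[(tert-butyldimethylsilyl)oxy]methyl}-6-(hydroxymethyl)-6-(3-hydroxypropyl)-4,4-dimethylcyclohex-2-en-1-one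
Product: 11 (6S,11R)-11-{[(tert-butyldimethylsilyl)oxy]methyl}-10,10-dimethyl-2-oxaspiro[5.5]undec-8-ene-3,7-dione (spiro δ-lactone: C10–C20H2–O–C7(=O)–C8H2–C9H2)
Conditions: TEMPO (2,2,6,6-tetramethylpiperidin-1-oxyl, 20 mol%), PhI(OAc)2 (2.5 equiv), CH2Cl2, rt
Reagents that add atoms: none
Why: Oxidative lactonisation of a 1,5-diol; the oxoammonium species should oxidise the unhindered C7 carbinol before the neopentyl C20 carbinol, and the six-membered lactol is then oxidised to the lactone with the carbonyl at C7.

Step 7
Reactants: 11 (6S,11R)-11-{[(tert-butyldimethylsilyl)oxy]methyl}-10,10-dimethyl-2-oxaspiro[5.5]undec-8-ene-3,7-dione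
Product: 12 (6S,11R)-11-{[(tert-butyldimethylsilyl)oxy]methyl}-4-(hydroxymethylidene)-10,10-dimethyl-2-oxaspiro[5.5]undec-8-ene-3,7-dione (enol form of the C8 formyl lactone; C15 introduced)
Conditions: LiN(SiMe3)2 (2.2 equiv), THF, −78 °C; HCO2CH2CF3 (1.5 equiv), −78 °C; aq. NH4Cl
Reagents that add atoms: 2,2,2-trifluoroethyl formate, O=COCC(F)(F)F
Why: Claisen-type formylation of the lactone enolate at C8; the C8 hydrogens are the only acidic C–H bonds of 11 because the C1 enone has no α- or γ-hydrogen, and the reactive formate allows the enolate to be consumed at −78 °C.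

Step 8
Reactants: 12 (6S,11R)-11-{[(tert-butyldimethylsilyl)oxy]methyl}-4-(hydroxymethylidene)-10,10-dimethyl-2-oxaspiro[5.5]undec-8-ene-3,7-dione
Product: 13 (6S,11R)-11-{[(tert-butyldimethylsilyl)oxy]methyl}-10,10-dimethyl-3,7-dioxo-4-(phenylselanyl)-2-oxaspiro[5.5]undec-8-ene-4-carbaldehyde (C8 epimers)
Conditions: PhSeCl (1.1 equiv), pyridine (1.2 equiv), CH2Cl2, 0 °C
Reagents that add atoms: benzeneselenenyl chloride, Cl[Se]c1ccccc1
Why: Electrophilic selenenylation of the enolised β-dicarbonyl unit at C8; the electron-poor ring A alkene should not react.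

Step 9
Reactants: 13 (6S,11R)-11-{[(tert-butyldimethylsilyl)oxy]methyl}-10,10-dimethyl-3,7-dioxo-4-(phenylselanyl)-2-oxaspiro[5.5]undec-8-ene-4-carbaldehyde; 14 buta-1,3-diene
Product: 16 (5R,8S,9S,10S)-aldehyde in which the spirolactone is cis-fused at C8–C9 to a cyclohexene ring C (C8, C9, C11, C12=C13, C14), C8 carrying the C15 formyl group cis to H9, with the C6 silyl ether and ring A enone unchanged, via formyl dienophile 15 (not isolated)
Conditions: 30% aq. H2O2 (2 equiv), CH2Cl2, 0 °C; cold aq. NaHCO3 wash, Na2SO4; then 14 (10 equiv), ZnCl2 (0.5 equiv), CH2Cl2/Et2O, 0 °C to rt, sealed vessel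
Reagents that add atoms: none
Why: Oxidation at selenium and syn-elimination towards the only β-hydrogens (C9) give the doubly activated alkene 15, which is taken directly into a Diels–Alder reaction. The suprafacial [4+2] addition forms C9–C11 and C8–C14 on one face and so gives the cis ring fusion and the quaternary C8; 14 should approach the face of C8=C9 flanked by the planar C1 carbonyl, anti to the sp3 C5/C4 flank, which sets C8 and C9 relative to C10.

Step 10
Reactants: 17 acetaldehyde; 18 benzeneselenol
Product: 19 1,1-bis(phenylselanyl)ethane
Conditions: 18 (2.1 equiv), ZnCl2 (0.5 equiv), CH2Cl2, rt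
Reagents that add atoms: none
Why: Lewis-acid-promoted selenoacetal formation from an aldehyde and a selenol, the standard entry to α-selenoalkyllithium reagents.

Step 11
Reactants: 16 (5R,8S,9S,10S)-C15 aldehyde; 19 1,1-bis(phenylselanyl)ethane
Product: 21 (5R,8S,9S,10S)-β-hydroxy selenide in which C8 carries C15H(OH)–C16H(SePh)–C17H3 (C15 and C16 epimers), via 1-(phenylselanyl)ethyllithium 20 (not isolated)
Conditions: 19 (1.5 equiv), n-BuLi (1.45 equiv), THF, −78 °C; then 16, −78 °C; aq. NH4Cl at −78 °C
Reagents that add atoms: none
Why: Selenium–lithium exchange gives 20, which adds to the aldehyde, the only unhindered electrophilic carbonyl of a substrate that has no acidic C–H. The cold quench is meant to forestall retro-aldol loss of C15, and the new C15 and C16 centres are erased in steps 12–14.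

Step 12
Reactants: 21 (5R,8S,9S,10S)-β-hydroxy selenide
Product: 22 (5R,8S,9S,10S,13R)-tetracyclic alcohol with ring D closed (C8–C15H(OH)–C16H(CH3)–C13–C14; C15 and C16 epimers), C12 now CH2
Conditions: Bu3SnH (1.3 equiv, syringe pump), AIBN (2,2'-azobis(2-methylpropionitrile), 0.2 equiv), benzene, 80 °C
Reagents that add atoms: none
Why: Homolysis of the C–Se bond gives a secondary C16 radical on an all-sp3 tether, which should close 5-exo-trig onto C13 of the C12=C13 bond, and the C12 radical then takes hydrogen from the stannane. The radical can reach C13 only on the face that carries C15, so the bicyclo[3.2.1]octane and the C13 configuration follow from the tether.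

Step 13
Reactants: 22 (5R,8S,9S,10S,13R)-tetracyclic C15 alcohol
Product: 23 (5R,8S,9S,10S,13R)-C15 ketone (16-deoxy precursor of 24, C16 epimers), a non-enolisable β-keto lactone at C8
Conditions: Dess–Martin periodinane (1.5 equiv), CH2Cl2, rt
Reagents that add atoms: none
Why: Dess–Martin oxidation of a hindered secondary carbinol under neutral conditions that should spare the silyl ether, the enone and the lactone.

Step 14
Reactants: 23 (5R,8S,9S,10S,13R)-C15 ketone
Product: 24 (5R,8S,9S,10S,13R,16S)-6-O-(tert-butyldimethylsilyl) ether of the target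
Conditions: KN(SiMe3)2 (1.3 equiv), THF, −78 °C; then 2-(phenylsulfonyl)-3-phenyloxaziridine (1.5 equiv), −78 °C; aq. NH4Cl
Reagents that add atoms: 2-(phenylsulfonyl)-3-phenyloxaziridine, O=S(=O)(c1ccccc1)N1OC1c1ccccc1
Why: Enolate hydroxylation with an N-sulfonyloxaziridine; C16–H is the only enolisable position (C8, C10 and C4 are quaternary, C2 is vinylic). Oxygen should be delivered to the exo face of the C15=C16 enolate, anti to the C9–C11–C12 bridge, which places the hydroxyl exo and the methyl endo (16S) whatever the C16 configuration of 23.

Step 15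
Reactants: 24 (5R,8S,9S,10S,13R,16S)-6-O-(tert-butyldimethylsilyl) ether
Product: 25 CNP0530135.1, (5R,8S,9S,10S,13R,16S)-6,16-dihydroxy-1,15-dioxo-6,7-seco-ent-kaur-2-en-7,20-olide
Conditions: HF·pyridine, pyridine/THF, 0 °C to rt
Reagents that add atoms: none
Why: Fluoride-mediated cleavage of the primary silyl ether under buffered acidic conditions, chosen because the β-keto lactone and the α-ketol are sensitive to base.

## Compound list

1 | ethyl acetoacetate | CCOC(=O)CC(C)=O | starting material
2 | (tert-butyldimethylsilyloxy)acetaldehyde | O=CCO[Si](C)(C)C(C)(C)C | starting material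
3 | ethyl (2E)-2-acetyl-4-[(tert-butyldimethylsilyl)oxy]but-2-enoate (E shown; the 2Z isomer accompanies it) | CCOC(=O)/C(C(C)=O)=C/CO[Si](C)(C)C(C)(C)C | intermediate
4 | isobutyraldehyde (2-methylpropanal) | CC(C)C=O | starting material
5 | ethyl (3S)-2-acetyl-3-{[(tert-butyldimethylsilyl)oxy]methyl}-4,4-dimethyl-5-oxopentanoate (C2 epimers) | CCOC(=O)C(C(C)=O)[C@H](CO[Si](C)(C)C(C)(C)C)C(C)(C)C=O | intermediate (not isolated)
6 | ethyl (1S,6S)-6-{[(tert-butyldimethylsilyl)oxy]methyl}-5,5-dimethyl-2-oxocyclohex-3-ene-1-carboxylate (trans isomer written, C10 epimerisable) | CC1(C)C=CC(=O)[C@@H](C(=O)OCC)[C@@H]1CO[Si](C)(C)C(C)(C)C | intermediate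
7 | methyl acrylate | C=CC(=O)OC | starting material
8 | ethyl (1R,6R)-6-{[(tert-butyldimethylsilyl)oxy]methyl}-1-(3-methoxy-3-oxopropyl)-5,5-dimethyl-2-oxocyclohex-3-ene-1-carboxylate | CC1(C)C=CC(=O)[C@](CCC(=O)OC)(C(=O)OCC)[C@@H]1CO[Si](C)(C)C(C)(C)C | intermediate
9 | (5R,6S)-5-{[(tert-butyldimethylsilyl)oxy]methyl}-6-(hydroxymethyl)-6-(3-hydroxypropyl)-4,4-dimethylcyclohex-2-en-1-ol (C1 epimers) | CC1(C)C=CC(O)[C@](CCCO)(CO)[C@@H]1CO[Si](C)(C)C(C)(C)C | intermediate
10 | (5R,6S)-5-{[(tert-butyldimethylsilyl)oxy]methyl}-6-(hydroxymethyl)-6-(3-hydroxypropyl)-4,4-dimethylcyclohex-2-en-1-one | CC1(C)C=CC(=O)[C@](CCCO)(CO)[C@@H]1CO[Si](C)(C)C(C)(C)C | intermediate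
11 | (6S,11R)-11-{[(tert-butyldimethylsilyl)oxy]methyl}-10,10-dimethyl-2-oxaspiro[5.5]undec-8-ene-3,7-dione | CC1(C)C=CC(=O)[C@]2(COC(=O)CC2)[C@@H]1CO[Si](C)(C)C(C)(C)C | intermediate
12 | (6S,11R)-11-{[(tert-butyldimethylsilyl)oxy]methyl}-4-(hydroxymethylidene)-10,10-dimethyl-2-oxaspiro[5.5]undec-8-ene-3,7-dione (enol geometry not fixed) | CC1(C)C=CC(=O)[C@]2(COC(=O)C(=CO)C2)[C@@H]1CO[Si](C)(C)C(C)(C)C | intermediate
13 | (6S,11R)-11-{[(tert-butyldimethylsilyl)oxy]methyl}-10,10-dimethyl-3,7-dioxo-4-(phenylselanyl)-2-oxaspiro[5.5]undec-8-ene-4-carbaldehyde (C8 epimers) | CC1(C)C=CC(=O)[C@]2(COC(=O)C(C=O)([Se]c3ccccc3)C2)[C@@H]1CO[Si](C)(C)C(C)(C)C | intermediate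
14 | buta-1,3-diene | C=CC=C | starting material
15 | (6S,11R)-11-{[(tert-butyldimethylsilyl)oxy]methyl}-10,10-dimethyl-3,7-dioxo-2-oxaspiro[5.5]undeca-4,8-diene-4-carbaldehyde | CC1(C)C=CC(=O)[C@]2(COC(=O)C(C=O)=C2)[C@@H]1CO[Si](C)(C)C(C)(C)C | intermediate (not isolated)
16 | (5R,8S,9S,10S)-Diels–Alder aldehyde: spirolactone cis-fused at C8–C9 to cyclohexene ring C (C12=C13), C15 formyl on C8 cis to H9, C6 silyl ether | CC1(C)C=CC(=O)[C@]2(COC(=O)[C@@]3(C=O)CC=CC[C@H]32)[C@@H]1CO[Si](C)(C)C(C)(C)C | intermediate
17 | acetaldehyde | CC=O | starting material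
18 | benzeneselenol | [SeH]c1ccccc1 | starting material
19 | 1,1-bis(phenylselanyl)ethane | CC([Se]c1ccccc1)[Se]c1ccccc1 | intermediate
20 | 1-(phenylselanyl)ethyllithium | [Li]C(C)[Se]c1ccccc1 | intermediate (not isolated)
21 | (5R,8S,9S,10S)-β-hydroxy selenide: 16 with C15 as CH(OH) bonded to C16H(SePh)CH3 (C15 and C16 epimers) | CC1(C)C=CC(=O)[C@]2(COC(=O)[C@@]3(C(O)C(C)[Se]c4ccccc4)CC=CC[C@H]32)[C@@H]1CO[Si](C)(C)C(C)(C)C | intermediate
22 | (5R,8S,9S,10S,13R)-tetracyclic C15 alcohol with C16 methyl (C15 and C16 epimers), C6 silyl ether | CC1(C)C=CC(=O)[C@]2(COC(=O)[C@@]34C[C@@H](CC[C@H]32)C(C)C4O)[C@@H]1CO[Si](C)(C)C(C)(C)C | intermediate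
23 | (5R,8S,9S,10S,13R)-tetracyclic C15 ketone with C16 methyl (C16 epimers), C6 silyl ether | CC1(C)C=CC(=O)[C@]2(COC(=O)[C@@]34C[C@@H](CC[C@H]32)C(C)C4=O)[C@@H]1CO[Si](C)(C)C(C)(C)C | intermediate
24 | (5R,8S,9S,10S,13R,16S)-6-O-(tert-butyldimethylsilyl) ether of the target | CC1(C)C=CC(=O)[C@]2(COC(=O)[C@@]34C[C@@H](CC[C@H]32)[C@](C)(O)C4=O)[C@@H]1CO[Si](C)(C)C(C)(C)C | intermediate
25 | CNP0530135.1, (5R,8S,9S,10S,13R,16S)-6,16-dihydroxy-1,15-dioxo-6,7-seco-ent-kaur-2-en-7,20-olide | CC1(C)C=CC(=O)[C@]2(COC(=O)[C@@]34C[C@@H](CC[C@H]32)[C@](C)(O)C4=O)[C@@H]1CO | target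

## Step count and least certain steps

Total: 15 steps. Longest linear sequence: 14 steps (steps 1–9 and 11–15, from 1); step 10 is a one-step side branch.

Step 2 (key step). Most likely failure: slow or poorly face-selective conjugate addition, because a hindered enamine must attack a β-carbon that carries the silyloxymethyl group; in addition 3 can drift to its deconjugated enol-ether tautomer, or exchange its alkylidene part with the amine, before it is attacked. Fallback, setting out from 3 and 4 and returning at 6: 4 is condensed with (S)-2-(methoxymethyl)pyrrolidine to the stoichiometric chiral enamine (S)-2-(methoxymethyl)-1-(2-methylprop-1-en-1-yl)pyrrolidine F1. This far more nucleophilic enamine adds to 3 without a catalyst to give the 2-aminodihydropyran adduct F2. Aqueous acetic acid opens F2 to 5 and releases the auxiliary, and TsOH·H2O in toluene closes 5 to 6 as in step 2. Either enantiomer of the auxiliary is available.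

Step 3. Most likely failure: poor facial selectivity in the C10 alkylation, because the axial C4 methyl group on the face anti to C6 opposes the directing effect of the C5 arm. Fallback, setting out from 6 and returning at 11, in which a ring enforces the relation instead of a facial preference:
- Aqueous HF in MeCN removes the silyl group and the freed C6 carbinol lactonises onto the C20 ester (C10 epimerises as needed) to give the cis-fused keto γ-lactone F3.
- Michael addition of F3 to 7 (Cs2CO3, MeCN) can only give the cis-fused bicycle, that is C9 trans to C6, as F4.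
- i-Bu2AlH gives the tetraol F5 and MnO2 the enone triol F6.
- TEMPO/PhI(OAc)2 closes the δ-lactone from the unhindered C7 carbinol and the C20 carbinol (six-membered lactol preferred over the seven-membered one with the C6 carbinol) to give the hydroxy spirolactone F7.
- TBSCl and imidazole in DMF give 11.

Step 7. Most likely failure: consumption of the lactone enolate by conjugate addition to C3 of the ring A enone, or attack of the amide base on the enone, before formylation. Fallback, setting out from 11 and returning at 12: heating 11 with tert-butoxybis(dimethylamino)methane in toluene at 80 °C introduces C15 without a metal enolate and gives the enaminone F8; brief treatment with 1 M HCl in THF at 0 °C hydrolyses F8 to 12.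

Step 9. Most likely failure: loss of the formyl dienophile by hydration or self-condensation before cycloaddition, or insufficient facial bias at room temperature. Fallback, setting out from 11 and returning at 16, built on an isolable dienophile that tolerates stronger Lewis acids at low temperature:
- LiN(SiMe3)2 and then ClC(=O)SEt give the S-ethyl thioester F9.
- PhSeCl/pyridine gives the selenide F10, and H2O2 the unsaturated thioester lactone F11.
- F11 is combined with 14 and EtAlCl2 in CH2Cl2 at −40 °C to give the adduct F12.
- Fukuyama reduction of F12 (Et3SiH, Pd/C, acetone) gives 16. The survival of the two C=C bonds under these conditions would have to be checked.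

Step 12. Most likely failure: hydrogen transfer to the secondary C16 radical before ring closure, or partial 6-endo closure to a bicyclo[2.2.2]octane. Fallback, setting out from 16 and returning at 23, built on a faster-cyclising vinyl radical:
- HC≡CMgBr adds to the aldehyde of 16 to give the propargylic alcohol F13.
- Bu3SnH/AIBN at high stannane concentration adds tin to the alkyne terminus and the resulting C16 vinyl radical closes 5-exo onto C13 to give the vinylstannane F14.
- HCl in CHCl3 removes tin to give the exocyclic alkene F15, and Dess–Martin oxidation gives the 15-oxo-16(17)-ene F16.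
- Conjugate reduction of the unhindered exocyclic enone with [(Ph3P)CuH]6 in wet benzene, which should spare the hindered ring A enone, gives 23.

## Further compounds

F1 | step 2 | (S)-2-(methoxymethyl)-1-(2-methylprop-1-en-1-yl)pyrrolidine | COC[C@@H]1CCCN1C=C(C)C
F2 | step 2 | ethyl 4-{[(tert-butyldimethylsilyl)oxy]methyl}-2-[(2S)-2-(methoxymethyl)pyrrolidin-1-yl]-3,3,6-trimethyl-3,4-dihydro-2H-pyran-5-carboxylate (C5 as in 6, aminal carbon unassigned) | CCOC(=O)C1=C(C)OC(N2CCC[C@H]2COC)C(C)(C)[C@H]1CO[Si](C)(C)C(C)(C)C
F3 | step 3 | cis-4,4-dimethyl-3a,4-dihydro-2-benzofuran-1,7(3H,7aH)-dione (C5 as in 6, C20 lactonised onto O6) | CC1(C)C=CC(=O)[C@H]2[C@@H]1COC2=O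
F4 | step 3 | methyl 3-[cis-4,4-dimethyl-1,7-dioxo-3,3a,4,7-tetrahydro-2-benzofuran-7a(1H)-yl]propanoate | CC1(C)C=CC(=O)[C@@]2(CCC(=O)OC)[C@@H]1COC2=O
F5 | step 3 | (5R,6S)-5,6-bis(hydroxymethyl)-6-(3-hydroxypropyl)-4,4-dimethylcyclohex-2-en-1-ol (C1 epimers) | CC1(C)C=CC(O)[C@](CCCO)(CO)[C@@H]1CO
F6 | step 3 | (5R,6S)-5,6-bis(hydroxymethyl)-6-(3-hydroxypropyl)-4,4-dimethylcyclohex-2-en-1-one | CC1(C)C=CC(=O)[C@](CCCO)(CO)[C@@H]1CO
F7 | step 3 | (6S,11R)-11-(hydroxymethyl)-10,10-dimethyl-2-oxaspiro[5.5]undec-8-ene-3,7-dione | CC1(C)C=CC(=O)[C@]2(COC(=O)CC2)[C@@H]1CO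
F8 | step 7 | (6S,11R)-11-{[(tert-butyldimethylsilyl)oxy]methyl}-4-[(dimethylamino)methylidene]-10,10-dimethyl-2-oxaspiro[5.5]undec-8-ene-3,7-dione | CC1(C)C=CC(=O)[C@]2(COC(=O)C(=CN(C)C)C2)[C@@H]1CO[Si](C)(C)C(C)(C)C
F9 | step 9 | S-ethyl (6S,11R)-11-{[(tert-butyldimethylsilyl)oxy]methyl}-10,10-dimethyl-3,7-dioxo-2-oxaspiro[5.5]undec-8-ene-4-carbothioate (C8 epimers) | CC1(C)C=CC(=O)[C@]2(COC(=O)C(C(=O)SCC)C2)[C@@H]1CO[Si](C)(C)C(C)(C)C
F10 | step 9 | S-ethyl (6S,11R)-11-{[(tert-butyldimethylsilyl)oxy]methyl}-10,10-dimethyl-3,7-dioxo-4-(phenylselanyl)-2-oxaspiro[5.5]undec-8-ene-4-carbothioate (C8 epimers) | CC1(C)C=CC(=O)[C@]2(COC(=O)C(C(=O)SCC)([Se]c3ccccc3)C2)[C@@H]1CO[Si](C)(C)C(C)(C)C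
F11 | step 9 | S-ethyl (6S,11R)-11-{[(tert-butyldimethylsilyl)oxy]methyl}-10,10-dimethyl-3,7-dioxo-2-oxaspiro[5.5]undeca-4,8-diene-4-carbothioate | CC1(C)C=CC(=O)[C@]2(COC(=O)C(C(=O)SCC)=C2)[C@@H]1CO[Si](C)(C)C(C)(C)C
F12 | step 9 | (5R,8R,9S,10S)-S-ethyl thioester analogue of 16 (C15 as C(=O)SEt on C8) | CC1(C)C=CC(=O)[C@]2(COC(=O)[C@@]3(C(=O)SCC)CC=CC[C@H]32)[C@@H]1CO[Si](C)(C)C(C)(C)C
F13 | step 12 | (5R,8S,9S,10S)-propargylic alcohol: 16 with C15 as CH(OH) bonded to an ethynyl group (C15 epimers) | CC1(C)C=CC(=O)[C@]2(COC(=O)[C@@]3(C(O)C#C)CC=CC[C@H]32)[C@@H]1CO[Si](C)(C)C(C)(C)C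
F14 | step 12 | (5R,8S,9S,10S,13R)-ring D vinylstannane: C15 carbinol, C16=C17H(SnBu3) | CC1(C)C=CC(=O)[C@]2(COC(=O)[C@@]34C[C@@H](CC[C@H]32)C(=C[Sn](CCCC)(CCCC)CCCC)C4O)[C@@H]1CO[Si](C)(C)C(C)(C)C
F15 | step 12 | (5R,8S,9S,10S,13R)-15-hydroxy-16(17)-ene (C15 epimers), C6 silyl ether | CC1(C)C=CC(=O)[C@]2(COC(=O)[C@@]34C[C@@H](CC[C@H]32)C(=C)C4O)[C@@H]1CO[Si](C)(C)C(C)(C)C
F16 | step 12 | (5R,8S,9S,10S,13R)-15-oxo-16(17)-ene, C6 silyl ether | CC1(C)C=CC(=O)[C@]2(COC(=O)[C@@]34C[C@@H](CC[C@H]32)C(=C)C4=O)[C@@H]1CO[Si](C)(C)C(C)(C)C
A1 | alternative 1 | 2-{3-[(tert-butyldimethylsilyl)oxy]propyl}-2-{[(4-methoxyphenyl)methoxy]methyl}-6,6-dimethylcyclohex-3-ene-1-carboxylic acid (C5 and C10 as in 25) | CC1(C)CC=C[C@@](COCc2ccc(OC)cc2)(CCCO[Si](C)(C)C(C)(C)C)[C@@H]1C(O)=O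
A2 | alternative 2 | ethyl 3-(cis-5,5-dimethyl-2-oxobicyclo[4.2.0]oct-7-en-1-yl)propanoate (C5 and C10 as in 25) | CC1(C)CCC(=O)[C@]2(CCC(=O)OCC)C=C[C@H]12
A3 | alternative 2 | acetylene | C#C
A4 | alternative 3 | 2,3-dihydro-15-deoxo-15-hydroxy analogue of 24 (cis-15,16-diol, C6 silyl ether) | CC1(C)CCC(=O)[C@]2(COC(=O)[C@@]34C[C@@H](CC[C@H]32)[C@](C)(O)[C@@H]4O)[C@@H]1CO[Si](C)(C)C(C)(C)C
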